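**Missing charge.** Of the starting material charged to the north-east run, 74.2% stands outside the target, whose readings average 25.8% from 6.00 min to 50.0 min. The west run is flat too, reading 11% at 15.0 min and 13% at 50.0 min. So leave the time alone and look at the catalyst.

| flask | starting material | gas phase | catalyst | remark | time |
|---|---|---|---|---|---|
| west | 0.10 M | 6.3 mM (held) | 0.13 mol% | run made earlier |  |
| north-east | 0.10 M | 6.3 mM (held) | 0.3 mol% | run made earlier |  |
| east | 0.15 M | 6.3 mM (held) | 0.2 mol% | run made earlier |  |
| flask | 0.10 M | 6.3 mM (held) | 0.2 mol% |  | 1.0 h |

| run | time / min | target / % |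
|---|---|---|
| west | 4.00 | 12 |
| west | 6.00 | 14 |
| west | 8.00 | 15 |
| west | 15.0 | 11 |
| west | 20.0 | 12 |
| west | 30.0 | 16 |
| west | 50.0 | 13 |
| north-east | 6.00 | 26 |
| north-east | 15.0 | 26 |
| north-east | 20.0 | 27 |
| north-east | 30.0 | 26 |
| north-east | 40.0 | 25 |
| north-east | 50.0 | 25 |
| east | 4.00 | 11 |
| east | 12.0 | 19 |
| east | 20.0 | 16 |
| east | 30.0 | 20 |
| east | 50.0 | 18 |

(readings scatter by 1.5 percentage points)

1. the target standing at 1.0 h, as a percentage of the starting material charged
2. concentration of dissolved gas in solution at 1.0 h, in percent of saturation

- at the start none of the gas phase is in solution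

**Turnover number.** Divide each plateau, as a fraction of the charge, by the catalyst loading, also a fraction of the charge. West averages 13.0%, which gives 100. North-east gives 86.1. East, at the flask's loading but 0.15 M of starting material, averages 18.2%, which gives 91.2. Carry their mean, 92.5, the plateau target per catalyst charged. West reads higher than north-east, and those two runs differ in catalyst loading, so use the mean only between their loadings.

**Decision.** Charge the flask at 0.2 mol% and add no time: my reckoning gives 18.5% target.

**Forecast.** The forecast says 19% target and 100% of saturation, on the ground that “Product therefore follows catalyst concentration”.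

**Result.** The flask gives 19.0% target and 100% of saturation. At 1.00 h the flask holds 0% of its starting material and 100% of its catalyst. The flask's turnover number is 95.2, beside the 92.5 carried from the readings.

    gas phase ⇌ dissolved gas, rate k1*(csat - [dissolved gas]) (kL = 5.90 min⁻¹)
    starting material + dissolved gas + catalyst → catalyst + target (k = 1.63 × 10⁵ M⁻² min⁻¹)
    starting material + dissolved gas → uncatalysed product (k = 27.5 M⁻¹ min⁻¹)
    starting material + target → side product (k = 6.99 M⁻¹ min⁻¹)

**Next flask.** For a neighbour at 0.5 mol% of catalyst, the carried number gives 46.2% target. The computed neighbour reaches 32.7%, less than that, a turnover number of 65.4.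

All runs were generated by integration for substances that don't exist; scatter was added.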